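Rings A and B are identical all-cis (2S,3S,6R)-2-methylpiperidin-3-ols. The (CH2)11 tether from C6 of ring A to the enal β-carbon and the (CH2)10 tether from C6 of ring B to the α-carbon carry no functional group. Each tether is therefore cut between its second and third methylene counted from C6. One double mixed Kolbe electrolysis of two molecules of a ring propanoic acid with one central diacid forges both bonds. This completes the C36 skeleton without touching a stereocentre. The precursors are an N-Boc, O-TBS ring acid and a diacid whose E-enal is held as its dimethyl acetal, so a single acid treatment then releases the target.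

Key step: step 15

Remark on the chemistry: the aminal carbon (C6) of every ring intermediate before the allylation is an epimeric mixture. It is erased on ionisation and is therefore written without configuration.

Step 1
Reactants: 1 2-acetylfuran; 2 (S)-2-methylpropane-2-sulfinamide
Product: 4 (S)-N-[(1S)-1-(furan-2-yl)ethyl]-2-methylpropane-2-sulfinamide, via N-sulfinyl ketimine 3 (not isolated)
Conditions: Ti(OEt)4 (2 equiv), THF, 65 °C; then NaBH4, −48 °C; chromatography
Reagents that add atoms: none
Why: Auxiliary-controlled reductive amination: Ti(OEt)4 drives condensation to the E-ketimine, and borohydride bound to the sulfinyl oxygen in a closed chair-like transition state should deliver hydride to one face and set the (S)-carbinamine centre (later C2 of both rings), the minor diastereomer being removable by chromatography.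

Step 2
Reactants: 4 (S)-N-[(1S)-1-(furan-2-yl)ethyl]-2-methylpropane-2-sulfinamide
Product: 6 tert-butyl N-[(1S)-1-(furan-2-yl)ethyl]carbamate, via amine hydrochloride 5 (not isolated)
Conditions: HCl (4 M in dioxane), MeOH, 0 °C → rt; evaporate; Boc2O, Et3N, CH2Cl2, rt
Reagents that add atoms: di-tert-butyl dicarbonate, CC(C)(C)OC(=O)OC(=O)OC(C)(C)C
Why: Acid methanolysis of the S–N bond followed by Boc protection exchanges the auxiliary for the carbamate without touching the C–N stereocentre.

Step 3
Reactants: 6 tert-butyl N-[(1S)-1-(furan-2-yl)ethyl]carbamate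
Product: 7 tert-butyl (2S)-6-hydroxy-2-methyl-3-oxo-3,6-dihydropyridine-1(2H)-carboxylate
Conditions: mCPBA (1.2 equiv), CH2Cl2, 0 °C → rt
Reagents that add atoms: mCPBA, OOC(=O)c1cccc(Cl)c1
Why: Aza-Achmatowicz rearrangement: peracid oxidation opens the furan to a Z-configured 4-oxo-enal that the carbamate nitrogen captures as the six-membered hemiaminal, with furan C2 becoming the C3 ketone, furan C5 becoming C6 and the C2 stereocentre untouched.

Step 4
Reactants: 7 tert-butyl (2S)-6-hydroxy-2-methyl-3-oxo-3,6-dihydropyridine-1(2H)-carboxylate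
Product: 8 tert-butyl (2S)-6-methoxy-2-methyl-3-oxo-3,6-dihydropyridine-1(2H)-carboxylate
Conditions: HC(OMe)3 (3 equiv), p-TsOH·H2O (2 mol%), CH2Cl2, 0 °C → rt
Reagents that add atoms: trimethyl orthoformate, COC(OC)OC
Why: Acid-catalysed N,O-acetal formation, with the orthoester as methoxy source and water scavenger, blocks ring–chain tautomerism during the reductions that follow.

Step 5
Reactants: 8 tert-butyl (2S)-6-methoxy-2-methyl-3-oxo-3,6-dihydropyridine-1(2H)-carboxylate
Product: 10 tert-butyl (2S,3S)-3-hydroxy-6-methoxy-2-methylpiperidine-1-carboxylate, via saturated ketone 9 (not isolated)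
Conditions: H2 (1 atm), Pd/C, EtOAc, rt; filter; add MeOH, NaBH4, −40 → 0 °C
Reagents that add atoms: none
Why: Catalytic hydrogenation saturates the enone C4=C5 bond, and in the N-Boc piperidin-3-one A(1,3) strain holds the C2 methyl axial, so borohydride attacks C3 axially from the opposite face (substrate-controlled ketone reduction) and should give the 3S alcohol cis to the methyl group.

Step 6
Reactants: 10 tert-butyl (2S,3S)-3-hydroxy-6-methoxy-2-methylpiperidine-1-carboxylate
Product: 11 tert-butyl (2S,3S)-3-[(tert-butyldimethylsilyl)oxy]-6-methoxy-2-methylpiperidine-1-carboxylate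
Conditions: TBSCl, imidazole, DMF, rt
Reagents that add atoms: tert-butyldimethylsilyl chloride, CC(C)(C)[Si](C)(C)Cl
Why: Imidazole-promoted silylation leaves the acid-sensitive aminal and the Boc group alone and protects O3 for the Lewis acid, oxidation and electrolysis steps.

Step 7
Reactants: 11 tert-butyl (2S,3S)-3-[(tert-butyldimethylsilyl)oxy]-6-methoxy-2-methylpiperidine-1-carboxylate; 12 allyltrimethylsilane
Product: 13 tert-butyl (2S,3S,6S)-6-allyl-3-[(tert-butyldimethylsilyl)oxy]-2-methylpiperidine-1-carboxylate (all-cis)
Conditions: 12 (2 equiv), BF3·OEt2 (1.2 equiv), CH2Cl2, −78 °C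
Reagents that add atoms: none
Why: Hosomi–Sakurai allylation of an N-acyliminium ion: BF3 ionises the aminal, A(1,3) strain with the Boc group keeps the C2 methyl pseudoaxial, and stereoelectronically preferred axial attack through a chair-like transition state brings the allyl group onto the face that carries the methyl, which should set C6 in the 2,6-cis (all-cis) relationship.

Step 8
Reactants: 13 tert-butyl (2S,3S,6S)-6-allyl-3-[(tert-butyldimethylsilyl)oxy]-2-methylpiperidine-1-carboxylate
Product: 15 tert-butyl (2S,3S,6R)-3-[(tert-butyldimethylsilyl)oxy]-6-(3-hydroxypropyl)-2-methylpiperidine-1-carboxylate, via B-alkyl-9-BBN adduct 14 (not isolated)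
Conditions: 9-BBN-H, THF, 0 °C → rt; then aq. NaOH, H2O2 (30%), 0 °C
Reagents that add atoms: hydrogen peroxide, OO
Why: Hydroboration–oxidation of the only alkene with bulky 9-BBN places boron, then oxygen, on the terminal carbon and leaves all ring stereocentres as they are.

Step 9
Reactants: 15 tert-butyl (2S,3S,6R)-3-[(tert-butyldimethylsilyl)oxy]-6-(3-hydroxypropyl)-2-methylpiperidine-1-carboxylate
Product: 17 3-[(2S,5S,6S)-1-(tert-butoxycarbonyl)-5-[(tert-butyldimethylsilyl)oxy]-6-methylpiperidin-2-yl]propanoic acid, via aldehyde 16 (not isolated)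
Conditions: TEMPO (0.2 equiv), PhI(OAc)2 (2.2 equiv), MeCN/H2O (1:1), rt
Reagents that add atoms: water, O
Why: Oxoammonium-catalysed (TEMPO/PhI(OAc)2) oxidation in aqueous acetonitrile carries the primary alcohol through the aldehyde hydrate to the acid under nearly neutral conditions that spare Boc and TBS, and no stereocentre lies next to the new carbonyl.

Step 10
Reactants: 18 methyl undec-10-enoate
Product: 20 methyl 11-hydroxyundecanoate, via B-alkyl-9-BBN adduct 19 (not isolated)
Conditions: 9-BBN-H, THF, 0 °C → rt; then aq. NaOAc, H2O2 (30%), 0 °C → rt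
Reagents that add atoms: hydrogen peroxide, OO
Why: Anti-Markovnikov hydroboration–oxidation, in which 9-BBN ignores the ester and the acetate-buffered peroxide work-up avoids saponification.

Step 11
Reactants: 20 methyl 11-hydroxyundecanoate
Product: 21 methyl 11-oxoundecanoate
Conditions: TEMPO (0.1 equiv), PhI(OAc)2 (1.1 equiv), CH2Cl2, rt
Reagents that add atoms: none
Why: TEMPO/PhI(OAc)2 oxidation in dry CH2Cl2 stops at the aldehyde because no hydrate can form.

Step 12
Reactants: 21 methyl 11-oxoundecanoate (two molecules)
Product: 22 dimethyl (10E)-10-formylhenicos-10-enedioate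
Conditions: pyrrolidine (0.1 equiv), AcOH (0.1 equiv), 4 Å MS, toluene, rt → 50 °C
Reagents that add atoms: none
Why: Amine/acid-catalysed self-aldol condensation: the enamine of one molecule adds to the iminium ion of a second and elimination gives the α-branched enal, a single constitutional product because donor and acceptor are the same aldehyde, with the thermodynamically preferred E geometry (β-chain trans to CHO) that the target needs.

Step 13
Reactants: 22 dimethyl (10E)-10-formylhenicos-10-enedioate
Product: 23 dimethyl (10E)-10-(dimethoxymethyl)henicos-10-enedioate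
Conditions: HC(OMe)3 (3 equiv), PPTS (5 mol%), CH2Cl2, rt; Et3N quench
Reagents that add atoms: trimethyl orthoformate, COC(OC)OC
Why: Acid-catalysed acetalisation with an orthoester masks the aldehyde at its final oxidation level without moving or isomerising the alkene, and the methyl esters are inert.

Step 14
Reactants: 23 dimethyl (10E)-10-(dimethoxymethyl)henicos-10-enedioate
Product: 25 (10E)-10-(dimethoxymethyl)henicos-10-enedioic acid, via dipotassium salt 24 (not isolated)
Conditions: KOH (2.5 equiv), THF/MeOH/H2O, rt; then cold aq. KH2PO4 to pH ≈ 5, EtOAc extraction; used promptly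
Reagents that add atoms: potassium hydroxide, [K+].[OH-]
Why: Ester saponification leaves the base-stable acetal untouched, and protonation with a cold phosphate buffer instead of mineral acid frees both carboxyl groups without hydrolysing the allylic acetal.

Step 15
Reactants: 17 3-[(2S,5S,6S)-1-(tert-butoxycarbonyl)-5-[(tert-butyldimethylsilyl)oxy]-6-methylpiperidin-2-yl]propanoic acid (two molecules incorporated, used in excess); 25 (10E)-10-(dimethoxymethyl)henicos-10-enedioic acid
Product: 26 fully protected bis-piperidine, (2E)-1,1-dimethoxy-2-[10-(ring B)decyl]-14-(ring A)tetradec-2-ene, both rings being (2R,5S,6S)-1-(tert-butoxycarbonyl)-5-[(tert-butyldimethylsilyl)oxy]-6-methylpiperidin-2-yl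
Conditions: 17 (6 equiv), 25 (1 equiv), NaOMe (5 mol% of total CO2H), dry MeOH, Pt foil anode, stainless-steel cathode, undivided cell, ca. 150 mA cm−2, 30–40 °C, until the electrolyte turns faintly basic; aq. NaHCO3 extraction to recover acids; chromatography
Reagents that add atoms: none
Why: Mixed (crossed) Kolbe electrolysis: each carboxylate held on the platinum anode gives up one electron and CO2, and the primary radicals, crowded in the thin anode layer at high current density, pair faster than they are oxidised further, so a ring–CH2CH2 radical from 17 joins the terminal CH2 radical at each end of 25. The closest known reaction is the crossed Kolbe coupling of the side-chain carboxyl of N-protected glutamic acid derivatives with fatty acids, which has the same nitrogen-to-carboxyl spacing as 17 and the same primary–primary bond type; here it simply runs at both ends of one diacid. No ring is closed and no stereocentre is formed, and the six existing ones sit at least two atoms from any radical carbon and so stay intact. The selectivity needed is cross- over homo-coupling, which is purely statistical and is pushed by about three equivalents of 17 per carboxyl group of 25; because both ends of 25 take the same partner there is no regiochemical issue, the neutral by-products (the dimer of 17 and oligomers of 25) differ clearly from 26 in size, and half-coupled acid is recovered by base extraction and electrolysed again. Chemoselectivity rests on the substrates: the radicals are primary and unstabilised (little Hofer–Moest over-oxidation), in the 2,6-diaxial N-Boc chair the C2–H bond is equatorial and out of reach for a 1,5-hydrogen shift while both α C–H bonds are badly aligned for anodic α-methoxylation of the carbamate, and the radical ends of 25 are separated from the alkene by seven and eight methylenes, so cyclisation cannot compete. The acetal makes the trisubstituted alkene less electron-rich than an allylic ether would, keeps the aldehyde away from radicals and cathode, and is safe in methanol because exchange with the solvent regenerates it.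

Step 16
Reactants: 26 fully protected bis-piperidine
Product: 27 target, (2E)-14-[(2R,5S,6S)-5-hydroxy-6-methylpiperidin-2-yl]-2-{10-[(2R,5S,6S)-5-hydroxy-6-methylpiperidin-2-yl]decyl}tetradec-2-enal
Conditions: TFA/H2O (9:1), 0 °C → rt; evaporate; aq. Na2CO3, CHCl3/i-PrOH extraction
Reagents that add atoms: water, O
Why: Global acidolysis: both Boc groups, both silyl ethers and the acetal are all acid-labile, the ammonium salts keep the nitrogen atoms away from the liberated enal, no stereocentre is affected and the E-enal is the thermodynamic isomer, so one operation should give the target after mild basification.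

Compound list
1 | 2-acetylfuran | CC(=O)c1ccco1 | starting material
2 | (S)-2-methylpropane-2-sulfinamide | CC(C)(C)[S@](=O)N | starting material
3 | (S,E)-N-[1-(furan-2-yl)ethylidene]-2-methylpropane-2-sulfinamide | CC(C)(C)[S@](=O)/N=C(\C)c1ccco1 | intermediate
4 | (S)-N-[(1S)-1-(furan-2-yl)ethyl]-2-methylpropane-2-sulfinamide | CC(C)(C)[S@](=O)N[C@@H](C)c1ccco1 | intermediate
5 | (1S)-1-(furan-2-yl)ethanamine hydrochloride | C[C@H](N)c1ccco1.Cl | intermediate
6 | tert-butyl N-[(1S)-1-(furan-2-yl)ethyl]carbamate | CC(C)(C)OC(=O)N[C@@H](C)c1ccco1 | intermediate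
7 | tert-butyl (2S)-6-hydroxy-2-methyl-3-oxo-3,6-dihydropyridine-1(2H)-carboxylate (C6 epimers) | C[C@@H]1N(C(=O)OC(C)(C)C)C(O)C=CC1=O | intermediate
8 | tert-butyl (2S)-6-methoxy-2-methyl-3-oxo-3,6-dihydropyridine-1(2H)-carboxylate (C6 epimers) | C[C@@H]1N(C(=O)OC(C)(C)C)C(OC)C=CC1=O | intermediate
9 | tert-butyl (2S)-6-methoxy-2-methyl-3-oxopiperidine-1-carboxylate (C6 epimers) | C[C@@H]1N(C(=O)OC(C)(C)C)C(OC)CCC1=O | intermediate
10 | tert-butyl (2S,3S)-3-hydroxy-6-methoxy-2-methylpiperidine-1-carboxylate (C6 epimers) | C[C@@H]1N(C(=O)OC(C)(C)C)C(OC)CC[C@@H]1O | intermediate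
11 | tert-butyl (2S,3S)-3-[(tert-butyldimethylsilyl)oxy]-6-methoxy-2-methylpiperidine-1-carboxylate (C6 epimers) | C[C@@H]1N(C(=O)OC(C)(C)C)C(OC)CC[C@@H]1O[Si](C)(C)C(C)(C)C | intermediate
12 | allyltrimethylsilane | C=CC[Si](C)(C)C | starting material
13 | tert-butyl (2S,3S,6S)-6-allyl-3-[(tert-butyldimethylsilyl)oxy]-2-methylpiperidine-1-carboxylate | C[C@@H]1N(C(=O)OC(C)(C)C)[C@H](CC=C)CC[C@@H]1O[Si](C)(C)C(C)(C)C | intermediate
14 | B-[3-(ring)propyl]-9-borabicyclo[3.3.1]nonane adduct of 13 | C[C@@H]1N(C(=O)OC(C)(C)C)[C@H](CCCB2C3CCCC2CCC3)CC[C@@H]1O[Si](C)(C)C(C)(C)C | intermediate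
15 | tert-butyl (2S,3S,6R)-3-[(tert-butyldimethylsilyl)oxy]-6-(3-hydroxypropyl)-2-methylpiperidine-1-carboxylate | C[C@@H]1N(C(=O)OC(C)(C)C)[C@H](CCCO)CC[C@@H]1O[Si](C)(C)C(C)(C)C | intermediate
16 | tert-butyl (2S,3S,6S)-3-[(tert-butyldimethylsilyl)oxy]-2-methyl-6-(3-oxopropyl)piperidine-1-carboxylate | C[C@@H]1N(C(=O)OC(C)(C)C)[C@H](CCC=O)CC[C@@H]1O[Si](C)(C)C(C)(C)C | intermediate
17 | 3-[(2S,5S,6S)-1-(tert-butoxycarbonyl)-5-[(tert-butyldimethylsilyl)oxy]-6-methylpiperidin-2-yl]propanoic acid | C[C@@H]1N(C(=O)OC(C)(C)C)[C@H](CCC(=O)O)CC[C@@H]1O[Si](C)(C)C(C)(C)C | intermediate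
18 | methyl undec-10-enoate | C=CCCCCCCCCC(=O)OC | starting material
19 | methyl 11-(9-borabicyclo[3.3.1]nonan-9-yl)undecanoate | COC(=O)CCCCCCCCCCB1C2CCCC1CCC2 | intermediate
20 | methyl 11-hydroxyundecanoate | COC(=O)CCCCCCCCCCO | intermediate
21 | methyl 11-oxoundecanoate | COC(=O)CCCCCCCCCC=O | intermediate
22 | dimethyl (10E)-10-formylhenicos-10-enedioate | COC(=O)CCCCCCCCC/C=C(/C=O)CCCCCCCCC(=O)OC | intermediate
23 | dimethyl (10E)-10-(dimethoxymethyl)henicos-10-enedioate | COC(=O)CCCCCCCCC/C=C(/C(OC)OC)CCCCCCCCC(=O)OC | intermediate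
24 | dipotassium (10E)-10-(dimethoxymethyl)henicos-10-enedioate | [K+].[K+].[O-]C(=O)CCCCCCCCC/C=C(/C(OC)OC)CCCCCCCCC(=O)[O-] | intermediate
25 | (10E)-10-(dimethoxymethyl)henicos-10-enedioic acid | OC(=O)CCCCCCCCC/C=C(/C(OC)OC)CCCCCCCCC(=O)O | intermediate
26 | fully protected bis-piperidine (two N-Boc, two O-TBS, dimethyl acetal; E-alkene; both rings 2S,3S,6R in ring numbering) | C[C@@H]1N(C(=O)OC(C)(C)C)[C@H](CCCCCCCCCCC/C=C(/C(OC)OC)CCCCCCCCCC[C@@H]2CC[C@H](O[Si](C)(C)C(C)(C)C)[C@H](C)N2C(=O)OC(C)(C)C)CC[C@@H]1O[Si](C)(C)C(C)(C)C | intermediate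
27 | (2E)-14-[(2R,5S,6S)-5-hydroxy-6-methylpiperidin-2-yl]-2-{10-[(2R,5S,6S)-5-hydroxy-6-methylpiperidin-2-yl]decyl}tetradec-2-enal | C[C@@H]1N[C@H](CCCCCCCCCCC/C=C(/C=O)CCCCCCCCCC[C@@H]2CC[C@H](O)[C@H](C)N2)CC[C@@H]1O | target

Total steps: 16.
Longest linear sequence: 11 steps (steps 1–9, 15, 16). The central fragment needs steps 10–14.

Steps most likely to fail

**Step 15.** Productive radical pairing may be swamped by homocoupling, disproportionation and over-oxidation to cations. The anode may also foul with lipophilic material. The fallback sets out from 17 and 25 and returns at 26. Both acids are esterified with N-hydroxyphthalimide (DIC, cat. DMAP, CH2Cl2). This gives the redox-active ester of the ring acid F1 and the bis(redox-active ester) of the central diacid F2. These are then joined reductively instead of oxidatively, by nickel-electrocatalytic doubly decarboxylative C(sp3)–C(sp3) coupling. The conditions are NiCl2(dme), a terpyridine-type ligand, NaI, DMF, a sacrificial Zn anode, a carbon cathode and excess F1. This is a known way to unite two primary alkyl fragments under neutral, aprotic conditions that spare acetal, carbamate and alkene. The same two bonds are formed and 26 results.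

**Step 7.** Facial selectivity in the attack on the N-acyliminium ion may be poor, or the Lewis acid may strip the Boc group. The fallback sets out from 11 and returns at 17. It sets C6 by hydride delivery to a cyclic imine instead of carbon delivery to an iminium ion.
- Mild aqueous acid (AcOH/THF/H2O) gives the hemiaminal F3.
- Ley–Griffith oxidation (cat. Pr4N[RuO4], NMO, 4 Å MS, CH2Cl2) gives the N-Boc lactam F4.
- But-3-enylmagnesium bromide (THF, −78 °C) opens it to the keto carbamate F5.
- TFA and then base close the cyclic imine F6.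
- NaBH4 (MeOH, −78 °C) attacks axially, anti to the axial silyloxy group, to give the 2,6-cis piperidine F7 with both alkyl groups equatorial.
- Boc2O gives the butenyl carbamate F8.
- Ozonolysis (O3, then Me2S) gives aldehyde 16, and Pinnick oxidation (NaClO2, NaH2PO4, 2-methylbut-2-ene) gives 17.

**Step 16.** Cleavage of the silyl ethers may be slowed by the neighbouring ammonium centres. Long acid exposure could then hydrate or condense the enal. The fallback sets out from 26 and returns at 27. It removes the groups one kind at a time with orthogonal reagents. Bu4NF (THF) gives the bis-carbamate diol acetal F9. PPTS in wet acetone gives the bis-carbamate diol enal F10, which can be purified as a neutral compound. Brief anhydrous HCl in dioxane followed by aq. NaHCO3 gives 27.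

Further compounds
F1 | step 15 | 1,3-dioxoisoindolin-2-yl 3-[(2S,5S,6S)-1-(tert-butoxycarbonyl)-5-[(tert-butyldimethylsilyl)oxy]-6-methylpiperidin-2-yl]propanoate | C[C@@H]1N(C(=O)OC(C)(C)C)[C@H](CCC(=O)ON2C(=O)c3ccccc3C2=O)CC[C@@H]1O[Si](C)(C)C(C)(C)C
F2 | step 15 | bis(1,3-dioxoisoindolin-2-yl) (10E)-10-(dimethoxymethyl)henicos-10-enedioate | O=C(CCCCCCCCC/C=C(/C(OC)OC)CCCCCCCCC(=O)ON1C(=O)c2ccccc2C1=O)ON1C(=O)c2ccccc2C1=O
F3 | step 7 | tert-butyl (2S,3S)-3-[(tert-butyldimethylsilyl)oxy]-6-hydroxy-2-methylpiperidine-1-carboxylate (C6 epimers) | C[C@@H]1N(C(=O)OC(C)(C)C)C(O)CC[C@@H]1O[Si](C)(C)C(C)(C)C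
F4 | step 7 | tert-butyl (2S,3S)-3-[(tert-butyldimethylsilyl)oxy]-2-methyl-6-oxopiperidine-1-carboxylate | C[C@@H]1N(C(=O)OC(C)(C)C)C(=O)CC[C@@H]1O[Si](C)(C)C(C)(C)C
F5 | step 7 | tert-butyl N-[(2S,3S)-3-[(tert-butyldimethylsilyl)oxy]-6-oxodec-9-en-2-yl]carbamate | C[C@H](NC(=O)OC(C)(C)C)[C@H](CCC(=O)CCC=C)O[Si](C)(C)C(C)(C)C
F6 | step 7 | (2S,3S)-6-(but-3-enyl)-3-[(tert-butyldimethylsilyl)oxy]-2-methyl-2,3,4,5-tetrahydropyridine | C[C@@H]1N=C(CCC=C)CC[C@@H]1O[Si](C)(C)C(C)(C)C
F7 | step 7 | (2S,3S,6R)-6-(but-3-enyl)-3-[(tert-butyldimethylsilyl)oxy]-2-methylpiperidine | C[C@@H]1N[C@H](CCC=C)CC[C@@H]1O[Si](C)(C)C(C)(C)C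
F8 | step 7 | tert-butyl (2S,3S,6R)-6-(but-3-enyl)-3-[(tert-butyldimethylsilyl)oxy]-2-methylpiperidine-1-carboxylate | C[C@@H]1N(C(=O)OC(C)(C)C)[C@H](CCC=C)CC[C@@H]1O[Si](C)(C)C(C)(C)C
F9 | step 16 | bis-N-Boc diol dimethyl acetal (26 without the two silyl groups) | C[C@@H]1N(C(=O)OC(C)(C)C)[C@H](CCCCCCCCCCC/C=C(/C(OC)OC)CCCCCCCCCC[C@@H]2CC[C@H](O)[C@H](C)N2C(=O)OC(C)(C)C)CC[C@@H]1O
F10 | step 16 | bis-N-Boc diol enal (27 with both nitrogen atoms Boc-protected) | C[C@@H]1N(C(=O)OC(C)(C)C)[C@H](CCCCCCCCCCC/C=C(/C=O)CCCCCCCCCC[C@@H]2CC[C@H](O)[C@H](C)N2C(=O)OC(C)(C)C)CC[C@@H]1O
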